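The route treats the six-membered carbocycle as a benzene ring that has lost its aromaticity. Two neighbouring syn oxygens at C2 and C3, directly next to the C4=C5 double bond, are exactly what a bacterial arene dioxygenase installs. Since C4 ends as a plain CH, it can temporarily hold the halogen that orients the enzyme. In that mapping C1, the fully substituted carbinol carbon, lies para to the halogen, and the wild-type facial sense corresponds to the wanted antipode. The key step converts flat, achiral bromobenzene into an enantiopure bromocyclohexadiene cis-diol in one operation, forming both C–O bonds. C6 and C1 are then relayed from these centres by substrate control.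

Key step: step 1

Numbering: all intermediates keep the target numbering (C1 quaternary carbinol carbon, C2 and C3 acetoxy carbons, C4=C5 alkene, C6 secondary carbinol carbon, C7 exocyclic CH2). The lower face carries the C2, C3 and C6 oxygens and the upper face carries the C1 hydroxyl. PMB = 4-methoxybenzyl.

Assumption: the recombinant toluene dioxygenase strain is treated as a biocatalyst grown in house, so bromobenzene is the purchased substrate of step 1.

Step 1
Reactants: 1 bromobenzene
Product: 2 (1S,2S)-3-bromocyclohexa-3,5-diene-1,2-diol (C–Br = future C4; adjacent carbinol = future C3; second carbinol = future C2)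
Conditions: E. coli JM109 (pDTG601) expressing toluene dioxygenase, IPTG induction, glucose-fed mineral salts medium, air sparge, pH 7, 30–35 °C, slow feed of 1; cells removed, EtOAc extraction, crystallisation, cold storage
Reagents that add atoms: dioxygen, O=O
Why: Toluene dioxygenase is a Rieske-type non-heme iron oxygenase: two electrons from NADH pass through a reductase and a ferredoxin to a mononuclear ferrous site, O2 binds there side-on above the arene, and the iron-bound peroxide hands both oxygen atoms to one face of the ortho,meta π bond (future C3–C2) before protonation releases the cis-diol. The closest known reaction type is this very one, the whole-cell cis-dihydroxylation of monohalobenzenes, a dearomatising syn-dioxygenation. No ring is closed, since the benzene ring of 1 simply becomes the cyclohexadiene that persists as the carbocycle of the target. Both new stereocentres (future C3 and C2) are controlled by the protein pocket, which seats the bromine as the orienting substituent and so presents only one bond and one enantioface to the iron centre, and the (1S,2S) diol is therefore expected as a single enantiomer. The step needs ortho,meta regiochemistry, one absolute sense and a stop at the diol stage: the halogen of the substrate secures the first two, and a host lacking the cis-diol dehydrogenase secures the last.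

Step 2
Reactants: 2 (1S,2S)-3-bromocyclohexa-3,5-diene-1,2-diol
Product: 3 (3aS,7aS)-4-bromo-2,2-dimethyl-3a,7a-dihydro-1,3-benzodioxole (bromodiene acetonide)
Conditions: 2,2-dimethoxypropane, cat. p-TsOH·H2O, CH2Cl2, 0 °C → rt, 30 min; aq. NaHCO3 wash (removes MeOH and acid); kept cold and used the same day
Reagents that add atoms: 2,2-dimethoxypropane, COC(C)(C)OC
Why: Acid-catalysed transketalisation ties the cis-diol into a cis-fused dioxolane, which blocks dehydration to bromophenol and creates the concave/convex bias used later, touches no stereocentre, and is followed by immediate use so that Diels–Alder dimerisation of the diene is avoided.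

Step 3
Reactants: 3 bromodiene acetonide
Product: 4 anti vinyl epoxide (oxirane across C1–C6 on the upper face; acetonide on the lower face; C1 R, C2 S, C3 S, C6 R)
Conditions: mCPBA (1.1 equiv), CH2Cl2, 0 °C → rt; aq. Na2SO3/NaHCO3 wash
Reagents that add atoms: mCPBA, OOC(=O)c1cccc(Cl)c1
Why: Prilezhaev epoxidation selects the unhalogenated, more nucleophilic C1=C6 alkene because bromine deactivates C4=C5, and the peracid approaches the convex face away from the dioxolane, so both oxirane carbons are set anti to the acetonide.

Step 4
Reactants: 4 anti vinyl epoxide
Product: 5 (3aS,4R,5S,7aS)-7-bromo-5-[(4-methoxybenzyl)oxy]-2,2-dimethyl-3a,4,5,7a-tetrahydro-1,3-benzodioxol-4-ol (C6–OPMB lower face; C1–OH upper face)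
Conditions: 4-methoxybenzyl alcohol (3 equiv), BF3·OEt2 (10 mol %), CH2Cl2, −40 → −20 °C; Et3N quench
Reagents that add atoms: 4-methoxybenzyl alcohol, COc1ccc(CO)cc1
Why: In this Lewis-acid-catalysed alcoholysis of a vinyl epoxide the allylic C6–O bond is the weaker one, so the alcohol attacks C6 from the lower face in an SN2-like trans opening with inversion, which places the C6 oxygen cis to the C2/C3 oxygens, while the low temperature and catalytic acid spare the acetonide and suppress self-etherification of the benzylic alcohol.

Step 5
Reactants: 5 C6 PMB ether with C1 secondary alcohol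
Product: 6 (3aR,5S,7aS)-7-bromo-5-[(4-methoxybenzyl)oxy]-2,2-dimethyl-5,7a-dihydro-1,3-benzodioxol-4(3aH)-one (C1 ketone)
Conditions: Dess–Martin periodinane (1.3 equiv), solid NaHCO3, CH2Cl2, 0 °C → rt; cold aq. Na2S2O3/NaHCO3 wash, short silica plug, used at once
Reagents that add atoms: none
Why: Dess–Martin oxidation runs under buffered, essentially neutral conditions, so the β,γ-unsaturated α,α'-dialkoxy ketone should form without enolisation, double-bond migration or β-alkoxide loss, and C2 and C6 keep their configuration.

Step 6
Reactants: 6 C1 ketone; 7 dibromomethane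
Product: 9 (3aS,5S,7aS)-7-bromo-5-[(4-methoxybenzyl)oxy]-2,2-dimethyl-4-methylidene-3a,4,5,7a-tetrahydro-1,3-benzodioxole (exocyclic C1=C7 alkene), via bis(bromozincio)methane 8 (not isolated)
Conditions: Zn dust, CH2Br2 (7), THF, −40 °C, TiCl4 dropwise, aged at 5 °C for 3 d; then 6 in CH2Cl2, 0 °C → rt; poured into Et2O/aq. NaHCO3
Reagents that add atoms: dibromomethane 7, BrCBr
Why: In the Takai–Lombardo methylenation the gem-dizinc species activated by TiCl4 is nucleophilic but practically non-basic, so it turns readily enolised β-alkoxy ketones into 1,1-disubstituted alkenes without epimerisation or elimination, and the THF-moderated medium should leave the vinyl bromide, acetonide and PMB ether intact.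

Step 7
Reactants: 9 exocyclic alkene
Product: 10 (3aR,4R,5S,7aS)-7-bromo-4-(hydroxymethyl)-5-[(4-methoxybenzyl)oxy]-2,2-dimethyl-3a,4,5,7a-tetrahydro-1,3-benzodioxol-4-ol (C1–OH upper face; C7H2OH lower face)
Conditions: OsO4 (3 mol %), N-methylmorpholine N-oxide (1.5 equiv), acetone–H2O 4:1, rt; aq. Na2SO3 quench
Reagents that add atoms: OsO4 (catalytic oxygen carrier), O=[Os](=O)(=O)=O; N-methylmorpholine N-oxide, C[N+]1([O-])CCOCC1; water, O
Why: In this Upjohn dihydroxylation OsO4 adds suprafacially to the exocyclic alkene only, because the bromoalkene is trisubstituted and electron-poor, and it comes from the convex upper face anti to both allylic oxygens (C2 and C6), so the new tertiary hydroxyl at C1 (R) ends trans to all three ring oxygens.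

Step 8
Reactants: 10 C1/C7 diol; 11 benzoyl chloride
Product: 12 [(3aR,4R,5S,7aS)-7-bromo-4-hydroxy-5-[(4-methoxybenzyl)oxy]-2,2-dimethyl-3a,4,5,7a-tetrahydro-1,3-benzodioxol-4-yl]methyl benzoate
Conditions: BzCl (11, 1.1 equiv), pyridine, CH2Cl2, 0 °C
Reagents that add atoms: benzoyl chloride 11, O=C(Cl)c1ccccc1
Why: This chemoselective O-acylation works because the primary C7 hydroxyl reacts far faster than the tertiary C1 hydroxyl, which is flanked by two oxygenated carbons and is inert without an acyl-transfer catalyst.

Step 9
Reactants: 12 bromo benzoate
Product: 13 [(3aR,4R,5S,7aR)-4-hydroxy-5-[(4-methoxybenzyl)oxy]-2,2-dimethyl-3a,4,5,7a-tetrahydro-1,3-benzodioxol-4-yl]methyl benzoate (C4–H; the descriptor at C3 changes only through CIP ranking)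
Conditions: Bu3SnH (1.5 equiv), AIBN (cat.), degassed toluene, 85 °C; aq. KF work-up
Reagents that add atoms: none
Why: In this radical chain hydrodebromination the stannyl radical abstracts bromine and the σ-vinyl radical at C4, whose orbital points away from the C6 side chain, is quenched by Bu3SnH faster than any hydrogen shift, while esters, ethers, the acetal and the free tertiary alcohol are inert and no stereocentre is involved.

Step 10
Reactants: 13 debrominated acetonide benzoate
Product: 15 [(1R,2R,3R,6S)-2,3-diacetoxy-1-hydroxy-6-[(4-methoxybenzyl)oxy]cyclohex-4-en-1-yl]methyl benzoate, via triol 14 (not isolated)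
Conditions: AcOH–H2O 4:1, 50 °C; evaporation with toluene; then Ac2O (3 equiv), pyridine, DMAP (cat.), CH2Cl2, 0 °C → rt
Reagents that add atoms: acetic anhydride, CC(=O)OC(C)=O
Why: Acid-catalysed acetal hydrolysis frees the C2/C3 diol while the PMB ether, the alkene and the benzoate (already on the thermodynamically preferred primary oxygen) are inert to aqueous acetic acid, and immediate DMAP-catalysed acetylation of the crude triol esterifies only the two secondary hydroxyls because the tertiary C1 hydroxyl is too hindered, so the migration-prone triol is never stored and no stereocentre is touched.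

Step 11
Reactants: 15 2,3-diacetate C6 PMB ether
Product: 16 [(1R,2R,3R,6S)-2,3-diacetoxy-1,6-dihydroxycyclohex-4-en-1-yl]methyl benzoate (CNP0130780.2)
Conditions: DDQ (1.3 equiv), CH2Cl2–pH 7 phosphate buffer 18:1, 0 °C; aq. NaHCO3 wash, rapid chromatography
Reagents that add atoms: none
Why: In this oxidative PMB ether cleavage DDQ takes hydride from the electron-rich benzylic CH2 through a charge-transfer complex, water traps the oxocarbenium ion and the hemiacetal collapses to the C6 alcohol with its C–O bond (and configuration) intact, while the cold, near-neutral medium leaves the three esters where they are.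

Compound list
1 | bromobenzene | Brc1ccccc1 | starting material
2 | (1S,2S)-3-bromocyclohexa-3,5-diene-1,2-diol | O[C@@H]1[C@H](O)C(Br)=CC=C1 | intermediate
3 | (3aS,7aS)-4-bromo-2,2-dimethyl-3a,7a-dihydro-1,3-benzodioxole | CC1(C)O[C@@H]2[C@H](O1)C(Br)=CC=C2 | intermediate
4 | anti C1–C6 vinyl epoxide of the bromodiene acetonide | CC1(C)O[C@@H]2[C@H](O1)C(Br)=C[C@H]3O[C@@H]23 | intermediate
5 | C6 PMB ether, C1 secondary alcohol | CC1(C)O[C@@H]2[C@H](O1)C(Br)=C[C@H](OCc1ccc(OC)cc1)[C@H]2O | intermediate
6 | C1 ketone | CC1(C)O[C@@H]2[C@H](O1)C(Br)=C[C@H](OCc1ccc(OC)cc1)C2=O | intermediate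
7 | dibromomethane | BrCBr | starting material
8 | bis(bromozincio)methane (gem-dizinc methylene donor, not isolated) | Br[Zn]C[Zn]Br | intermediate
9 | exocyclic C1=C7 methylene compound | CC1(C)O[C@@H]2[C@H](O1)C(Br)=C[C@H](OCc1ccc(OC)cc1)C2=C | intermediate
10 | C1 tertiary alcohol with C7 primary alcohol | CC1(C)O[C@@H]2[C@H](O1)C(Br)=C[C@H](OCc1ccc(OC)cc1)[C@]2(O)CO | intermediate
11 | benzoyl chloride | O=C(Cl)c1ccccc1 | starting material
12 | C7 benzoate, bromo acetonide | CC1(C)O[C@@H]2[C@H](O1)C(Br)=C[C@H](OCc1ccc(OC)cc1)[C@]2(O)COC(=O)c1ccccc1 | intermediate
13 | C7 benzoate, debrominated acetonide | CC1(C)O[C@@H]2[C@H](O1)C=C[C@H](OCc1ccc(OC)cc1)[C@]2(O)COC(=O)c1ccccc1 | intermediate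
14 | [(1S,2R,3R,6S)-1,2,3-trihydroxy-6-[(4-methoxybenzyl)oxy]cyclohex-4-en-1-yl]methyl benzoate (same spatial arrangement; C1 descriptor changes by CIP ranking only; not isolated) | O[C@@H]1[C@H](O)C=C[C@H](OCc2ccc(OC)cc2)[C@]1(O)COC(=O)c1ccccc1 | intermediate
15 | 2,3-diacetate with C6 PMB ether | CC(=O)O[C@@H]1[C@H](OC(C)=O)C=C[C@H](OCc2ccc(OC)cc2)[C@]1(O)COC(=O)c1ccccc1 | intermediate
16 | CNP0130780.2 | CC(=O)O[C@@H]1[C@H](OC(C)=O)C=C[C@H](O)[C@]1(O)COC(=O)c1ccccc1 | target

Total step count: 11
Longest linear sequence: 11 steps (1 → 16; 7 and 11 enter as purchased reagents)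

Steps most likely to fail

1. Step 6 (methylenation of the labile ketone).
- What may go wrong: titanium and zinc halides may ionise the doubly allylic C6 ether or strip the acetonide. The ketone may enolise and lose β-alkoxide on the way to aromatisation. Methylene transfer to the hindered carbonyl may stall.
- Fallback: a Peterson olefination sets out from ketone 6. Me3SiCH2MgCl premixed with anhydrous CeCl3 (THF, −78 °C) adds as a weakly basic organocerium nucleophile, expected from the upper face, to give the β-hydroxysilane F1. KH (THF, 0 °C) then triggers syn-elimination of silanolate in a medium free of Lewis acids. The carbinol configuration of F1 is erased in this elimination, and the sequence rejoins the route at alkene 9.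

2. Step 4 (alcoholysis of the vinyl epoxide).
- What may go wrong: the acid may promote self-condensation of the benzylic alcohol or loss of the acetonide. Inversion may erode through a cationic pathway, or attack may occur with allylic transposition.
- Fallback: this sequence sets out from epoxide 4 and separates C–O bond formation from protection. Aqueous KOH in DMSO (80 °C) opens the same allylic carbon by a purely anionic SN2 process to give the trans-diol F2. Bu2SnO (toluene, azeotropic water removal) converts it into the dibutylstannylene acetal F3. PMBCl with CsF in DMF then alkylates the less hindered allylic C6 oxygen, and the sequence rejoins the route at 5.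

3. Step 7 (osmylation that sets quaternary C1).
- What may go wrong: the hindered alkene, inductively deactivated by two allylic oxygens, may react sluggishly. Forcing conditions may erode facial selectivity, and the ring alkene may begin to compete.
- Fallback: this sequence sets out from alkene 9. mCPBA (NaHCO3-buffered CH2Cl2, 0 °C → rt) epoxidises the exocyclic alkene from the same convex face to give the spiro-epoxide F4, with oxygen on the upper face. Caesium benzoate with benzoic acid in DMF (70 °C) opens it at the unhindered CH2 terminus. This delivers the tertiary alcohol and the primary benzoate together and rejoins the route at 12, bypassing 10 and 11.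

Further compounds
F1 | step 6 | C1 β-hydroxysilane (CH2SiMe3 upper face, OH lower face) | CC1(C)O[C@@H]2[C@H](O1)C(Br)=C[C@H](OCc1ccc(OC)cc1)[C@@]2(O)C[Si](C)(C)C
F2 | step 4 | (3aS,4R,5S,7aS)-7-bromo-2,2-dimethyl-3a,4,5,7a-tetrahydro-1,3-benzodioxole-4,5-diol (trans C1/C6 diol) | CC1(C)O[C@@H]2[C@H](O1)C(Br)=C[C@H](O)[C@H]2O
F3 | step 4 | C1,C6-O-dibutylstannylene acetal of the trans-diol | CC1(C)O[C@@H]2[C@H](O1)C(Br)=C[C@@H]3O[Sn](CCCC)(CCCC)O[C@@H]23
F4 | step 7 | C1 spiro-epoxide (oxygen on the upper face) | CC1(C)O[C@@H]2[C@H](O1)C(Br)=C[C@H](OCc1ccc(OC)cc1)[C@]23CO3
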